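**Strategy**

Everything rests on cutting the bond between the bridge CH2 and aromatic C1' of ring B. The bridge carbon is carried on ring A C6 as an acetic acid, activated as its N-hydroxyphthalimide ester with both ring A enols capped as methyl ethers; ring B enters as the arylzinc at C1', flanked by two MOM ethers. One nickel-catalysed decarboxylative coupling joins them. It exploits the fact that this CH2 links two different electron-rich rings, dienone ring A and phloroglucinol ring B, a motif that electrophilic one-carbon bridging can only make as a mixture with both symmetric dimers. A single acid treatment then frees all four oxygens.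

Key step: step 10

**Remarks and assumptions**

- Numbering: ring A is the cyclohexa-2,5-dien-1-one (C1 carbonyl, C2 butanoyl, C3–O, C4 gem-dimethyl, C5–O, C6 bridge-bearing carbon). Ring B is numbered from the bridge-bearing carbon C1' (C2' and C6' oxygens, C3' butanoyl, C4' OMe, C5' H). The target has no stereocentre.
- Assumption: the bis(methyl enol ether) of ring A is drawn as the 3,5-di-O-methyl cross-conjugated dienone. Any regioisomeric bis(enol ether) would be equally aprotic in the coupling and would converge on the same target in the last step.
- Correction: direct zinc insertion into an aryl iodide gives the arylzinc iodide (as its LiCl adduct), so the ring B organometallic is written with iodide on zinc rather than chloride. The halide is a spectator.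

**Route**

Step 1
Reactants: 1 phloroglucinol; 2 butanoyl chloride
Product: 3 butyrylphloroglucinol [1-(2,4,6-trihydroxyphenyl)butan-1-one]
Conditions: AlCl3 (3 equiv), MeNO2/CH2Cl2, 0 °C to 40 °C; aq. HCl work-up
Reagents that add atoms: none
Why: Friedel–Crafts C-acylation of the symmetric, strongly activated triol, where the chelated ortho-hydroxy ketone formed deactivates the ring towards a second acylation.

Step 2
Reactants: 3 butyrylphloroglucinol
Product: 4 butyrylfilicinic acid [2-butanoyl-3,5-dihydroxy-4,4-dimethylcyclohexa-2,5-dien-1-one]
Conditions: NaOMe (3 equiv), MeI (2.1 equiv), MeOH, 0 °C to rt; aq. HCl work-up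
Reagents that add atoms: iodomethane, CI
Why: Dearomatising geminal C-methylation of the acylphloroglucinol polyanion (Riedl-type alkylation), which is C-nucleophilic in methanol, with limited MeI so that the vinylogous acid 4 should be separable from under- and over-methylated material.

Step 3
Reactants: 4 butyrylfilicinic acid; 5 tert-butyl bromoacetate
Product: 6 tert-butyl 2-(5-butanoyl-2,4-dihydroxy-3,3-dimethyl-6-oxocyclohexa-1,4-dien-1-yl)acetate
Conditions: NaOMe (2.0 equiv), MeOH, 0 °C; 5 (1.05 equiv), 0 °C to rt; aq. citric acid work-up
Reagents that add atoms: none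
Why: SN2 C-alkylation of the dianion at the last ring CH (C6), the same carbon nucleophilicity used in step 2, with a soft alpha-halo ester in protic medium that favours carbon over oxygen; the bulky tert-butyl ester resists methanolysis and slows a second alkylation.

Step 4
Reactants: 6 tert-butyl 2-(5-butanoyl-2,4-dihydroxy-3,3-dimethyl-6-oxocyclohexa-1,4-dien-1-yl)acetate
Product: 7 tert-butyl 2-(5-butanoyl-2,4-dimethoxy-3,3-dimethyl-6-oxocyclohexa-1,4-dien-1-yl)acetate
Conditions: TMSCHN2 (3 equiv), MeOH/toluene (1:4), 0 °C to rt; AcOH quench
Reagents that add atoms: trimethylsilyldiazomethane, C[Si](C)(C)C=[N+]=[N-]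
Why: O-methylation of the two acidic enols by diazomethane released in the flask, where proton transfer followed by methyl transfer to oxygen avoids the C-methylation at C6 that a methyl halide and base would cause.

Step 5
Reactants: 7 tert-butyl 2-(5-butanoyl-2,4-dimethoxy-3,3-dimethyl-6-oxocyclohexa-1,4-dien-1-yl)acetate
Product: 8 2-(5-butanoyl-2,4-dimethoxy-3,3-dimethyl-6-oxocyclohexa-1,4-dien-1-yl)acetic acid
Conditions: TFA/CH2Cl2 (1:4), anhydrous, 0 °C to rt; toluene azeotrope
Reagents that add atoms: none
Why: Acidolysis of the tert-butyl ester with loss of isobutene, run without water so that the methyl enol ethers, which need water to hydrolyse, should persist.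

Step 6
Reactants: 8 2-(5-butanoyl-2,4-dimethoxy-3,3-dimethyl-6-oxocyclohexa-1,4-dien-1-yl)acetic acid
Product: 9 1,3-dioxoisoindolin-2-yl 2-(5-butanoyl-2,4-dimethoxy-3,3-dimethyl-6-oxocyclohexa-1,4-dien-1-yl)acetate
Conditions: N-hydroxyphthalimide, DIC, DMAP (5 mol %), CH2Cl2, 0 °C to rt
Reagents that add atoms: N-hydroxyphthalimide, ON1C(=O)c2ccccc2C1=O
Why: Steglich-type carbodiimide esterification of an unhindered primary acid, under neutral conditions that leave the enol ethers and ketone untouched.

Step 7
Reactants: 10 5-methoxyresorcinol; 2 butanoyl chloride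
Product: 11 1-(2,4-dihydroxy-6-methoxyphenyl)butan-1-one
Conditions: AlCl3 (2.5 equiv), MeNO2/CH2Cl2, 0 °C to rt; aq. HCl work-up; chromatography
Reagents that add atoms: none
Why: Friedel–Crafts acylation that should favour the two equivalent sites ortho to OMe and para to a hydroxyl over the single site between the hydroxyls; the symmetric 2,6-dihydroxy-4-methoxy isomer is removed by chromatography and the temperature is kept low to spare the methyl ether.

Step 8
Reactants: 11 1-(2,4-dihydroxy-6-methoxyphenyl)butan-1-one
Product: 12 1-(2,4-dihydroxy-3-iodo-6-methoxyphenyl)butan-1-one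
Conditions: NIS (1.0 equiv), MeCN, 0 °C
Reagents that add atoms: N-iodosuccinimide, O=C1CCC(=O)N1I
Why: Electrophilic aromatic iodination directed to C3, because chelation of the 2-hydroxyl to the ketone fixes the ring bonds so that the carbon between the two hydroxyls (also para to OMe) is the most nucleophilic, as in the 3-iodination of 2,4-dihydroxyacetophenones; one equivalent limits di-iodination.

Step 9
Reactants: 12 1-(2,4-dihydroxy-3-iodo-6-methoxyphenyl)butan-1-one
Product: 13 1-[3-iodo-6-methoxy-2,4-bis(methoxymethoxy)phenyl]butan-1-one
Conditions: NaH (2.3 equiv), MOMCl (2.6 equiv), DMF, 0 °C to rt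
Reagents that add atoms: chloromethyl methyl ether, COCCl
Why: Williamson-type O-alkylation of both phenoxides, with NaH breaking the hydrogen-bond chelate of the hindered 2-hydroxyl so that it is capped as well.

Step 10
Reactants: 9 1,3-dioxoisoindolin-2-yl 2-(5-butanoyl-2,4-dimethoxy-3,3-dimethyl-6-oxocyclohexa-1,4-dien-1-yl)acetate; 13 1-[3-iodo-6-methoxy-2,4-bis(methoxymethoxy)phenyl]butan-1-one
Product: 15 fully protected target [2-butanoyl-6-{[3-butanoyl-4-methoxy-2,6-bis(methoxymethoxy)phenyl]methyl}-3,5-dimethoxy-4,4-dimethylcyclohexa-2,5-dien-1-one], via ring B arylzinc iodide 14 (not isolated)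
Conditions: 13 (2 equiv), Zn dust (BrCH2CH2Br, TMSCl activation), LiCl, THF, 50 °C; then 9, NiCl2(glyme) (20 mol %), 4,4'-di-tert-butyl-2,2'-bipyridine (40 mol %), THF/DMF, 25 °C
Reagents that add atoms: none
Why: Zinc inserts into the C–I bond of 13, helped by LiCl and the flanking MOM oxygens and tolerant of the hindered ketone, to give 14, which transmetalates to nickel; monovalent nickel then transfers one electron to the phthalimide ester of 9, which fragments to phthalimide anion, CO2 and the primary ring A–CH2 radical. Capture of this radical by divalent aryl nickel gives a trivalent alkyl(aryl)nickel species that reductively eliminates the CH2–C1' bond and returns monovalent nickel. The closest known reaction type is the nickel-catalysed decarboxylative Negishi arylation of redox-active esters, and benzylic-type radicals are known to couple with arylzinc reagents at nickel. No ring is closed and no stereocentre is formed. The step needs hetero-coupling only, secured because the bridge carbon is already bonded to ring A C6 and the aryl partner is one defined organometallic; it also needs bonding at the CH2 terminus of the allyl-type radical rather than at ring carbon C5, secured because C5 is a fully substituted enol ether carbon next to the gem-dimethyl centre while the CH2 end is unhindered. The arylzinc is not basic enough to enolise either butanoyl ketone and does not add to the vinylogous esters, and two equivalents offset slow transmetalation of the doubly ortho-substituted aryl.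

Step 11
Reactants: 15 fully protected target
Product: 17 target [2-butanoyl-6-[(3-butanoyl-2,6-dihydroxy-4-methoxyphenyl)methyl]-3,5-dihydroxy-4,4-dimethylcyclohexa-2,5-dien-1-one], via ring A triketone bis-MOM ether 16 (not isolated)
Conditions: 2 M aq. HCl/THF, 25 °C; then MeOH, 50 °C
Reagents that add atoms: water, O
Why: Acid hydrolysis of the two vinylogous methyl esters (conjugate addition of water, loss of methanol) followed by acetal cleavage of the two aryl MOM ethers, with the aryl methyl ether and both ketones inert to dilute HCl; the staging should free the ring B phenols only after ring A no longer carries an activated enol ether, which guards against ring closure to a xanthene.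

**Compound list**

1 | phloroglucinol | Oc1cc(O)cc(O)c1 | starting material
2 | butanoyl chloride | CCCC(=O)Cl | starting material
3 | butyrylphloroglucinol, 1-(2,4,6-trihydroxyphenyl)butan-1-one | CCCC(=O)c1c(O)cc(O)cc1O | intermediate
4 | butyrylfilicinic acid, 2-butanoyl-3,5-dihydroxy-4,4-dimethylcyclohexa-2,5-dien-1-one | CCCC(=O)C1=C(O)C(C)(C)C(O)=CC1=O | intermediate
5 | tert-butyl bromoacetate | CC(C)(C)OC(=O)CBr | starting material
6 | tert-butyl 2-(5-butanoyl-2,4-dihydroxy-3,3-dimethyl-6-oxocyclohexa-1,4-dien-1-yl)acetate | CCCC(=O)C1=C(O)C(C)(C)C(O)=C(CC(=O)OC(C)(C)C)C1=O | intermediate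
7 | tert-butyl 2-(5-butanoyl-2,4-dimethoxy-3,3-dimethyl-6-oxocyclohexa-1,4-dien-1-yl)acetate | CCCC(=O)C1=C(OC)C(C)(C)C(OC)=C(CC(=O)OC(C)(C)C)C1=O | intermediate
8 | 2-(5-butanoyl-2,4-dimethoxy-3,3-dimethyl-6-oxocyclohexa-1,4-dien-1-yl)acetic acid | CCCC(=O)C1=C(OC)C(C)(C)C(OC)=C(CC(=O)O)C1=O | intermediate
9 | 1,3-dioxoisoindolin-2-yl 2-(5-butanoyl-2,4-dimethoxy-3,3-dimethyl-6-oxocyclohexa-1,4-dien-1-yl)acetate (redox-active ester of ring A) | CCCC(=O)C1=C(OC)C(C)(C)C(OC)=C(CC(=O)ON2C(=O)c3ccccc3C2=O)C1=O | intermediate
10 | 5-methoxyresorcinol | COc1cc(O)cc(O)c1 | starting material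
11 | 1-(2,4-dihydroxy-6-methoxyphenyl)butan-1-one | CCCC(=O)c1c(O)cc(O)cc1OC | intermediate
12 | 1-(2,4-dihydroxy-3-iodo-6-methoxyphenyl)butan-1-one | CCCC(=O)c1c(OC)cc(O)c(I)c1O | intermediate
13 | 1-[3-iodo-6-methoxy-2,4-bis(methoxymethoxy)phenyl]butan-1-one | CCCC(=O)c1c(OC)cc(OCOC)c(I)c1OCOC | intermediate
14 | [3-butanoyl-4-methoxy-2,6-bis(methoxymethoxy)phenyl]zinc iodide (LiCl adduct in THF, not isolated) | CCCC(=O)c1c(OC)cc(OCOC)c([Zn]I)c1OCOC | intermediate
15 | 2-butanoyl-6-{[3-butanoyl-4-methoxy-2,6-bis(methoxymethoxy)phenyl]methyl}-3,5-dimethoxy-4,4-dimethylcyclohexa-2,5-dien-1-one | CCCC(=O)C1=C(OC)C(C)(C)C(OC)=C(Cc2c(OCOC)cc(OC)c(C(=O)CCC)c2OCOC)C1=O | intermediate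
16 | 2-butanoyl-6-{[3-butanoyl-4-methoxy-2,6-bis(methoxymethoxy)phenyl]methyl}-3,5-dihydroxy-4,4-dimethylcyclohexa-2,5-dien-1-one (not isolated) | CCCC(=O)C1=C(O)C(C)(C)C(O)=C(Cc2c(OCOC)cc(OC)c(C(=O)CCC)c2OCOC)C1=O | intermediate
17 | 2-butanoyl-6-[(3-butanoyl-2,6-dihydroxy-4-methoxyphenyl)methyl]-3,5-dihydroxy-4,4-dimethylcyclohexa-2,5-dien-1-one | CCCC(=O)C1=C(O)C(C)(C)C(O)=C(Cc2c(O)cc(OC)c(C(=O)CCC)c2O)C1=O | target

**Step count**

Total: 11 steps. Longest linear sequence: 8 steps (steps 1 to 6, then 10 and 11); the ring B branch is steps 7 to 9.

**Steps most likely to fail and fallbacks**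

Step 10. Transmetalation of the doubly ortho-substituted arylzinc to nickel may lag behind radical generation, so the ring A–CH2 radical could be lost to dimerisation or hydrogen abstraction; zinc insertion between two MOM ethers may also stall. The fallback abandons the radical coupling for a Mannich and ortho-quinone methide sequence that carries the bridge carbon on ring B. It sets out from 11 and 4. Aminomethylation of 11 with aqueous formaldehyde and dimethylamine in ethanol at rt should occur at C3, the carbon between the hydroxyls, under the same bond fixation as in step 8, giving 1-[3-(dimethylaminomethyl)-2,4-dihydroxy-6-methoxyphenyl]butan-1-one F1. Heating F1 with 4 in dioxane at 100 °C should expel dimethylamine to form 4-butanoyl-3-hydroxy-5-methoxy-2-methylidenecyclohexa-3,5-dien-1-one F2, which 4 traps at its ring CH by conjugate addition. Because the CH2 is bonded to ring B beforehand, only the mixed dimer is built, and the sequence comes back to the route at target 17 without protecting groups.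

Step 4. Methylation may spread over the three ring oxygens and the acyl enol oxygen, or stop at the chelated enol, giving regioisomeric or partly capped material that is hard to purify. The fallback replaces the one-pot kinetic methylation by a two-stage sequence whose first stage is under equilibrium control. It sets out from 6. Treatment with HC(OMe)3 in MeOH with catalytic PPTS at rt should etherify only the oxygen whose capping leaves the hydrogen-bonded acyl triketone intact, giving tert-butyl 2-(5-butanoyl-4-hydroxy-2-methoxy-3,3-dimethyl-6-oxocyclohexa-1,4-dien-1-yl)acetate F3. One equivalent of TMSCHN2 in MeOH/toluene then caps the remaining chelated enol, and the sequence comes back to the route at 7.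

Step 3. Alkylation may go to oxygen instead of carbon, or a second alkylation at the same carbon may give a quaternary centre. The fallback replaces SN2 alkylation by a three-component reductive alkylation. It sets out from 4. With tert-butyl glyoxylate, Hantzsch ester and catalytic L-proline in CH2Cl2 at rt, Knoevenagel condensation at the ring CH should give tert-butyl 2-(3-butanoyl-4-hydroxy-5,5-dimethyl-2,6-dioxocyclohex-3-en-1-ylidene)acetate F4, which is reduced in the flask by hydride transfer from the dihydropyridine. This path can only deliver the mono-C-alkyl product, and it comes back to the route at 6.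

**Further compounds**

F1 | step 10 | 1-[3-(dimethylaminomethyl)-2,4-dihydroxy-6-methoxyphenyl]butan-1-one | CCCC(=O)c1c(OC)cc(O)c(CN(C)C)c1O
F2 | step 10 | 4-butanoyl-3-hydroxy-5-methoxy-2-methylidenecyclohexa-3,5-dien-1-one | C=C1C(=O)C=C(OC)C(C(=O)CCC)=C1O
F3 | step 4 | tert-butyl 2-(5-butanoyl-4-hydroxy-2-methoxy-3,3-dimethyl-6-oxocyclohexa-1,4-dien-1-yl)acetate | CCCC(=O)C1=C(O)C(C)(C)C(OC)=C(CC(=O)OC(C)(C)C)C1=O
F4 | step 3 | tert-butyl 2-(3-butanoyl-4-hydroxy-5,5-dimethyl-2,6-dioxocyclohex-3-en-1-ylidene)acetate | CCCC(=O)C1=C(O)C(C)(C)C(=O)C(=CC(=O)OC(C)(C)C)C1=O
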